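The maple run charged capture agent at twice the substrate, the alder run at about half, and I want one constant that serves both runs and this equal-charge flask.

| flask | substrate | capture agent | remark | time |
|---|---|---|---|---|
| alder | 31 mM | 16 mM | run made earlier |  |
| maple | 31 mM | 62 mM | run made earlier |  |
| flask | 31 mM | 31.0 mM |  | 15 min |

- alder (time / min: target / %, trapped intermediate / %): 1.33: 2.6, 3.0; 3.00: 3.2, 7.1; 8.00: 3.1, 16.1; 20.0: 3.0, 28.9
- maple (time / min: target / %, trapped intermediate / %): 5.00: 3.8, 36.6; 10.0: 3.4, 55.4; 15.0: 2.0, 68.9; 20.0: 1.8, 77.2

(each reading ± 0.5 percentage points)

1. ratio of target to trapped intermediate at 4.0 s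
2. ratio of target to trapped intermediate at 15 min
3. which of target and trapped intermediate there is more of at 15 min



The first rung is the target. It stands near its level by the alder reading at 3.00 min, and the readings of both runs average 2.86%, though maple's sink from 3.8% to 1.8%, so this level is a rough reading.

The next rung is capture. With x the fraction of the substrate charge trapped and m the capture agent charge over the substrate charge, I try a second-order law, dx/dt = κ(1 − x)(m − x), which integrates to

κt = ln[(m − x) / (m(1 − x))] / (m − 1)

Maple's last reading gives 0.0495 min⁻¹, the capture constant κ, the rate per minute of trapping at equal charges with nothing yet trapped. Alder's last reading, at another charge ratio, gives 0.0496 min⁻¹.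

The capture clock, 1/κ = 20.2 min, runs longer than the target's rise, so I expect the flask to hold the target at its level while capture creeps on. At m = 1 the law becomes

x = κt / (1 + κt)

At 15 min this gives 42.6% trapped and a ratio of 0.0671. At 4.0 s the law gives about 0.330% trapped, so a target already at its level would give a ratio of 8.67, but alder's first reading stands at 1.33 min, later than that, so this estimate stays loose.

The forecast, reading the target as “a fast pre-equilibrium with substrate that feeds capture”, gives 0.07 (0.05 to 0.1) at 15 min and 10 (4 to 22) at 4.0 s, a value above mine, with trapped intermediate ahead at 15 min.

The flask gives 10.7 at 4.0 s and 0.0670 at 15 min, with trapped intermediate ahead at 15 min, 42.8% against 2.87%.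

    capture agent + intermediate B → trapped intermediate (k = 0.0480 M⁻¹ s⁻¹)
    substrate → intermediate A (k = 0.0300 s⁻¹)
    intermediate B ⇌ intermediate A (K = 0.710, k = 0.0480 s⁻¹)
    substrate → target (k = 0.00620 s⁻¹)
    substrate → intermediate B (k = 0.180 s⁻¹)

Of the substrate charged, the flask at 15.0 min holds 0% as substrate, 31.7% as intermediate B and 22.6% as intermediate A. The capture constant carries to the neighbour charged with 53 mM of capture agent: m = 1.71 in the integrated law gives 62.6% trapped at 15.0 min, and that neighbour holds 62.4%.

All runs were generated by integration with constants of no real substance, and the scatter is random.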